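The readings are simulated for an exercise, noise included.

The vessel is closed and stirred, at constant volume and temperature, and the way to read it is to follow one molecule of starting material until it has gone somewhere.

| flask | starting material | protic impurity | remark | time |
|---|---|---|---|---|
| west | 0.10 M | 0.035 M | run made earlier |  |
| south-west | 0.10 M | 0.084 M | run made earlier |  |
| amber | 0.10 M | 0.100 M |  | 2.0 min |
| teal | 0.10 M | 0.0500 M |  | 3.0 min |

| run | time / s | target / % | side product / % |
|---|---|---|---|
| west | 20.0 | 12.3 | 5.2 |
| west | 40.0 | 22.0 | 8.7 |
| west | 60.0 | 29.8 | 11.7 |
| west | 80.0 | 36.9 | 14.9 |
| south-west | 20.0 | 11.6 | 4.7 |
| south-west | 40.0 | 21.3 | 8.3 |
| south-west | 60.0 | 29.0 | 10.9 |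
| south-west | 80.0 | 34.7 | 14.1 |

(scatter of a reading: 0.3 percentage points)

- the flask that ends with the higher share of target in all that became target or side product, or "neither" when 2 percentage points or less lies between them (amber / teal / neither)
- share of target in all that became target or side product, amber
- share of target in all that became target or side product, teal

Two of us read these runs differently. The first holds that a molecule reaching the fork between target and side product takes target with a constant chance, a selectivity factor. If both paths have the same order in starting material, neither time nor impurity should move the share asked for.

The second points to the last readings. At 80.0 s, target falls from 36.9% in the west run to 34.7% in the south-west run, against a scatter of 0.3 percentage points. Scaled to the impurity gap between amber and teal, that drop makes 2.2 points against a margin of 2 points, so teal should come out ahead.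

The first answers that side product falls too: south-west over west is 0.940 for target and 0.946 for side product. Losses in equal proportion leave a share where it was.

I side with the first and reckon from the last readings, where the same scatter sits on the largest amounts of each run. The west share is 71.2% and the south-west share 71.1%, across 2.40 times the impurity. Pooled, they give the fork chance, the share of target in what passes the fork, 71.2%. I expect that in amber and in teal.

The forecast gives 71.5% for amber and 71.5% for teal, each from 69.5% to 73.5%, and so neither, reading “parallel paths of the same order”; its number stands slightly above mine.

The simulation gives 71.2% in amber and 71.2% in teal, so neither.

    starting material → side product (k = 0.00276 s⁻¹)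
    starting material → target (k = 0.00684 s⁻¹)
    starting material + protic impurity → quenched substrate (k = 0.0383 M⁻¹ s⁻¹)
    crystals ⇌ target, rate k4*(cs4 - [target]) while solid is left; crystals form when [target] > cs4 (solubility = 5.20 mM, k = 0.0663 s⁻¹)

The second reader's view holds for target counted on the charge: at ten times the asked time, amber holds 53.0% and teal 60.9%, with quenched substrate at 25.7% and 14.5%. The scheme gives the molecule a third way out, into quenched substrate, beside the two that the fork chance shares. In amber at 2.00 min, conversion of 78.8% less 20.7% quenched leaves 58.1% of the charge in target and side product, and the fork chance turns that into 41.4% target, against 41.4% in the flask, crystals counted.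

Take a neighbour, amber with 0.025 M of impurity, read at 2.00 min. The fork chance gives a share of 71.2% and, from the 65.6% of the charge that is neither left nor quenched, 46.7% target. The computed flask gives 71.2% and 46.7%.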